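**Strategy.** Each ring A (C1 arylethyl arm, C2 bridge, C3 OMe, C5 OH) is cut at C1–C2 and C5–C6. What remains is C2–C5 of both rings plus the bridging CH2. This is one unbranched nine-carbon chain oxygenated at chain positions 1, 3, 7 and 9, that is, dimethyl 3,7-dioxononanedioate. The key step exploits this hidden symmetry. The derived bis(1,3-dimethoxy-1-silyloxydiene) adds two molecules of an arylethyl alkynoate, which supply C1 and C6. Loss of methanol aromatises both rings in one operation, with OMe beside and OH para to the bridge. The activating C6 ester is benzyl, so hydrogenolysis and thermal decarboxylation finish the synthesis.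

Key step: step 9

Remark on stereochemistry: the target SMILES holds no stereogenic element, so the compound is achiral and there is no enantiomer to select. Only the alkene geometries of the enol ether and diene intermediates need control. The ketene-acetal double bonds are left undefined because they vanish on aromatisation.

Remark on design: a benzyl ester avoids saponifying a hindered, chelated salicylate. A neutral silylating scavenger in the key step keeps the methanol set free by the first ring closure away from the second diene.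

**Step 1**
Reactants: 1 pentanedioyl dichloride; 2 2,2-dimethyl-1,3-dioxane-4,6-dione (Meldrum's acid, 2.1 equiv)
Product: 3 5,5'-(1,5-dihydroxypentane-1,5-diylidene)bis(2,2-dimethyl-1,3-dioxane-4,6-dione)
Conditions: pyridine (4.4 equiv), CH2Cl2, 0 °C → rt, slow addition of 1; 1 M HCl wash; crude solid
Reagents that add atoms: none
Why: C-Acylation of the Meldrum's acid enolate by an aliphatic acid chloride is a standard reaction, and slow addition of 1 to an excess of 2/pyridine favours the twofold intermolecular acylation over enol-lactone closure of the mono-acylated intermediate.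

**Step 2**
Reactants: 3 bis(acyl Meldrum's acid)
Product: 4 dimethyl 3,7-dioxononanedioate
Conditions: MeOH, reflux
Reagents that add atoms: methanol, CO
Why: Alcoholysis of acyl Meldrum's acids (loss of acetone and CO2 through the acylketene, trapping by methanol) gives β-keto esters under neutral conditions, which leave the aldol-prone 1,5-diketone untouched.

**Step 3**
Reactants: 4 dimethyl 3,7-dioxononanedioate
Product: 5 dimethyl (2E,7E)-3,7-dimethoxynona-2,7-dienedioate
Conditions: HC(OMe)3 (6 equiv), conc. H2SO4 (cat.), MeOH, rt → 40 °C; solid K2CO3 quench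
Reagents that add atoms: trimethyl orthoformate, COC(OC)OC; methanol, CO
Why: Acid-catalysed ketalisation and elimination of methanol, with the orthoformate as water scavenger, converts β-keto esters into the conjugated (E)-3-methoxy-2-enoates (the thermodynamic isomers with ester and OMe anti), and the water-free methanolic medium works against cyclic enol ethers of the 1,5-dicarbonyl unit.

**Step 4**
Reactants: 5 dimethyl (2E,7E)-3,7-dimethoxynona-2,7-dienedioate
Product: 7 (3Z,6Z)-1,3,7,9-tetramethoxy-1,9-bis(trimethylsilyloxy)nona-1,3,6,8-tetraene (C5 on the outside of each diene), via dilithium bis(dienolate) 6 (not isolated)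
Conditions: LDA (commercial, 2.4 equiv), THF, −78 °C, 5 added to the base; TMSCl (3 equiv), −78 → 0 °C; evaporate, dry pentane, filter under Ar, use at once
Reagents that add atoms: chlorotrimethylsilane, C[Si](C)(C)Cl
Why: Kinetic γ-deprotonation of an (E)-3-methoxy-2-enoate by ester-bound LDA followed by O-silylation is the standard entry to Brassard-type dienes, and because the ester is cis to the γ-CH2 the dienolate is formed s-cis, so that allylic strain with the ester oxygens turns C5 to the outside and sets the (3Z,6Z) geometry.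

**Step 5**
Reactants: 8 3-(4-hydroxy-3-methoxyphenyl)propan-1-ol (dihydroconiferyl alcohol)
Product: 9 3-[4-(benzyloxy)-3-methoxyphenyl]propan-1-ol
Conditions: BnBr (1.05 equiv), K2CO3, acetone, reflux
Reagents that add atoms: benzyl bromide, BrCc1ccccc1
Why: Williamson etherification under carbonate conditions deprotonates only the phenol, so the primary alcohol stays free.

**Step 6**
Reactants: 9 3-[4-(benzyloxy)-3-methoxyphenyl]propan-1-ol
Product: 10 3-[4-(benzyloxy)-3-methoxyphenyl]propanal
Conditions: TEMPO (10 mol%), PhI(OAc)2 (1.1 equiv), CH2Cl2, rt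
Reagents that add atoms: none
Why: Oxoammonium (TEMPO) oxidation with PhI(OAc)2 as terminal oxidant stops at the aldehyde in the absence of water and tolerates the benzyl-protected electron-rich arene.

**Step 7**
Reactants: 10 3-[4-(benzyloxy)-3-methoxyphenyl]propanal
Product: 11 1-(benzyloxy)-4-(4,4-dibromobut-3-en-1-yl)-2-methoxybenzene
Conditions: CBr4 (2 equiv), PPh3 (4 equiv), CH2Cl2, 0 °C
Reagents that add atoms: carbon tetrabromide, BrC(Br)(Br)Br
Why: This is the first stage of the Corey–Fuchs homologation, in which the ylide Ph3P=CBr2 formed from PPh3 and CBr4 olefinates the aliphatic aldehyde in a Wittig reaction.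

**Step 8**
Reactants: 11 dibromoalkene; 12 benzyl chloroformate (1.3 equiv)
Product: 14 benzyl 5-[4-(benzyloxy)-3-methoxyphenyl]pent-2-ynoate, via lithium 4-[4-(benzyloxy)-3-methoxyphenyl]but-1-yn-1-ide 13 (not isolated)
Conditions: n-BuLi (2.1 equiv), THF, −78 °C; then 12, −78 → 0 °C
Reagents that add atoms: none
Why: This is the second stage of the Corey–Fuchs homologation, in which Br/Li exchange, Fritsch–Buttenberg–Wiechell-type loss of LiBr and deprotonation give acetylide 13, which the chloroformate acylates on carbon, the aryl ethers being inert to n-BuLi at −78 °C on this time scale.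

**Step 9**
Reactants: 7 bis-diene (1 equiv); 14 benzyl alkynoate (3 equiv, excess recovered)
Product: 17 dibenzyl 3,3'-methylenebis{2-[2-(4-benzyloxy-3-methoxyphenyl)ethyl]-6-hydroxy-4-methoxybenzoate}, via bis(cyclohexa-1,4-diene) cycloadduct 15 (not isolated), via bis(trimethylsilyl ether) of the bis-salicylate 16 (not isolated)
Conditions: N,O-bis(trimethylsilyl)acetamide (BSA, 3 equiv), neat melt (minimal o-xylene if needed), sealed tube, Ar, 130–140 °C; then THF/0.5 M aq HCl, rt
Reagents that add atoms: none
Why: Each electron-rich 1,1,3-trioxygenated diene of 7 adds to one molecule of 14 in a strongly asynchronous, normal-electron-demand [4+2] cycloaddition in which the nucleophilic terminus (chain C4/C6, attached to the central CH2) bonds to the β-carbon of the ynoate and the ketene-acetal carbon (chain C1/C9) to the α-carbon, giving 15. The closest known reaction type is the Diels–Alder/aromatisation of 1,3-dimethoxy-1-silyloxybutadienes (4-alkyl members included) and related oxygenated dienes with activated alkynes, β-alkyl alkynoates among them, to give 6-alkyl-4-methoxysalicylates. Both rings A close intermolecularly as six-membered carbocycles by [4+2] addition (bonds C2–C1 and C5–C6 in each), and 1,4-elimination of methanol from the mixed ketal at C5 and the C2–H, with the silyl rather than the methyl group finally lost from that oxygen as usual for this diene class, makes them aromatic, so the transient sp3 centres of 15 are erased and no stereocentre remains. Regioselectivity is the only selectivity needed and is secured by matched polarisation (largest HOMO coefficient at the diene terminus remote from the ketene acetal, largest LUMO coefficient at the ynoate β-carbon), which puts OMe beside the bridge, OH para to it and the ester on C6. The (3Z,6Z) geometry keeps the tether on the outside of each diene, so the s-cis conformer is reachable and a 1,5-H shift from the doubly allylic CH2 is geometrically excluded. BSA silylates the methanol and phenol set free by the first ring closure, which would otherwise protodesilylate the second, still unreacted ketene acetal, while excess 14 and a concentrated melt offset the low rate expected for a β-alkyl ynoate.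

**Step 10**
Reactants: 17 dibenzyl bis-salicylate
Product: 18 3,3'-methylenebis{6-hydroxy-2-[2-(4-hydroxy-3-methoxyphenyl)ethyl]-4-methoxybenzoic acid}
Conditions: H2 (1 atm), 10% Pd/C, THF–MeOH, rt
Reagents that add atoms: none
Why: Heterogeneous hydrogenolysis cleaves all four benzylic C–O bonds (two esters, two aryl ethers) under neutral conditions, which avoids saponification of a di-ortho-substituted chelated salicylate, while the diarylmethane C–C bonds and the methyl ethers are inert.

**Step 11**
Reactants: 18 bis(salicylic acid)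
Product: 19 4,4'-methylenebis{3-[2-(4-hydroxy-3-methoxyphenyl)ethyl]-5-methoxyphenol} (target)
Conditions: degassed DMF, Ar, 120–130 °C, until CO2 evolution ends
Reagents that add atoms: none
Why: Thermal protodecarboxylation by ipso-protonation is easy for benzoic acids with ortho-OH and para-OMe (the orsellinic/everninic acid type, which loses CO2 on moderate heating without a catalyst), and the neutral, oxygen-free medium protects the acid-sensitive electron-rich diarylmethane and the free phenols.

**Compound list**
1 | pentanedioyl dichloride | O=C(Cl)CCCC(=O)Cl | starting material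
2 | 2,2-dimethyl-1,3-dioxane-4,6-dione (Meldrum's acid) | CC1(C)OC(=O)CC(=O)O1 | starting material
3 | 5,5'-(1,5-dihydroxypentane-1,5-diylidene)bis(2,2-dimethyl-1,3-dioxane-4,6-dione) | CC1(C)OC(=O)C(=C(O)CCCC(O)=C2C(=O)OC(C)(C)OC2=O)C(=O)O1 | intermediate
4 | dimethyl 3,7-dioxononanedioate | COC(=O)CC(=O)CCCC(=O)CC(=O)OC | intermediate
5 | dimethyl (2E,7E)-3,7-dimethoxynona-2,7-dienedioate | COC(=O)/C=C(OC)\CCC/C(OC)=C\C(=O)OC | intermediate
6 | dilithium (3Z,6Z)-1,3,7,9-tetramethoxynona-1,3,6,8-tetraene-1,9-bis(olate) | [Li]OC(OC)=C/C(OC)=C/C/C=C(OC)/C=C(OC)O[Li] | intermediate (not isolated)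
7 | (3Z,6Z)-1,3,7,9-tetramethoxy-1,9-bis(trimethylsilyloxy)nona-1,3,6,8-tetraene | COC(O[Si](C)(C)C)=C/C(OC)=C/C/C=C(OC)/C=C(OC)O[Si](C)(C)C | intermediate
8 | 3-(4-hydroxy-3-methoxyphenyl)propan-1-ol | COc1cc(CCCO)ccc1O | starting material
9 | 3-[4-(benzyloxy)-3-methoxyphenyl]propan-1-ol | COc1cc(CCCO)ccc1OCc1ccccc1 | intermediate
10 | 3-[4-(benzyloxy)-3-methoxyphenyl]propanal | COc1cc(CCC=O)ccc1OCc1ccccc1 | intermediate
11 | 1-(benzyloxy)-4-(4,4-dibromobut-3-en-1-yl)-2-methoxybenzene | COc1cc(CCC=C(Br)Br)ccc1OCc1ccccc1 | intermediate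
12 | benzyl chloroformate | O=C(Cl)OCc1ccccc1 | starting material
13 | lithium 4-[4-(benzyloxy)-3-methoxyphenyl]but-1-yn-1-ide | [Li]C#CCCc1ccc(OCc2ccccc2)c(OC)c1 | intermediate (not isolated)
14 | benzyl 5-[4-(benzyloxy)-3-methoxyphenyl]pent-2-ynoate | O=C(OCc1ccccc1)C#CCCc1ccc(OCc2ccccc2)c(OC)c1 | intermediate
15 | bis(cyclohexa-1,4-diene) cycloadduct (transient sp3 centres, undefined mixture) | COC1=CC(OC)(O[Si](C)(C)C)C(C(=O)OCc2ccccc2)=C(CCc2ccc(OCc3ccccc3)c(OC)c2)C1CC1C(OC)=CC(OC)(O[Si](C)(C)C)C(C(=O)OCc2ccccc2)=C1CCc1ccc(OCc2ccccc2)c(OC)c1 | intermediate (not isolated)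
16 | dibenzyl 3,3'-methylenebis{2-[2-(4-benzyloxy-3-methoxyphenyl)ethyl]-4-methoxy-6-(trimethylsilyloxy)benzoate} | COc1cc(O[Si](C)(C)C)c(C(=O)OCc2ccccc2)c(CCc2ccc(OCc3ccccc3)c(OC)c2)c1Cc1c(OC)cc(O[Si](C)(C)C)c(C(=O)OCc2ccccc2)c1CCc1ccc(OCc2ccccc2)c(OC)c1 | intermediate (not isolated)
17 | dibenzyl 3,3'-methylenebis{2-[2-(4-benzyloxy-3-methoxyphenyl)ethyl]-6-hydroxy-4-methoxybenzoate} | COc1cc(O)c(C(=O)OCc2ccccc2)c(CCc2ccc(OCc3ccccc3)c(OC)c2)c1Cc1c(OC)cc(O)c(C(=O)OCc2ccccc2)c1CCc1ccc(OCc2ccccc2)c(OC)c1 | intermediate
18 | 3,3'-methylenebis{6-hydroxy-2-[2-(4-hydroxy-3-methoxyphenyl)ethyl]-4-methoxybenzoic acid} | COc1cc(O)c(C(=O)O)c(CCc2ccc(O)c(OC)c2)c1Cc1c(OC)cc(O)c(C(=O)O)c1CCc1ccc(O)c(OC)c1 | intermediate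
19 | 4,4'-methylenebis{3-[2-(4-hydroxy-3-methoxyphenyl)ethyl]-5-methoxyphenol} (CNP0079383.0, achiral) | COc1cc(CCc2cc(O)cc(OC)c2Cc2c(CCc3ccc(O)c(OC)c3)cc(O)cc2OC)ccc1O | target

**Total step count:** 11. **Longest linear sequence:** 7 steps (steps 5–8 or steps 1–4, then steps 9–11).

**Steps most likely to fail**

1. **Step 9.**
   - Risk: Bond formation between the secondary diene terminus and the β-alkyl-substituted ynoate carbon may be very slow. Thermal decay or protodesilylation of the ketene acetals could then outrun the second ring closure, and the reaction would stop at the mono-annulated stage.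
   - Fallback (sets out from 9 and 7, comes back at 17): The ynoate is replaced by the isomeric allenoate. This is a more reactive 2π partner, less hindered at the bond-forming sp carbon, and is known to give 6-alkylresorcylates with oxygenated silyloxydienes. Alcohol 9 is oxidised (TEMPO, PhI(OAc)2, MeCN–H2O) to 3-[4-(benzyloxy)-3-methoxyphenyl]propanoic acid F1. Oxalyl chloride with catalytic DMF converts it into 3-[4-(benzyloxy)-3-methoxyphenyl]propanoyl chloride F2. Et3N generates 3-[4-(benzyloxy)-3-methoxyphenyl]prop-1-en-1-one (the ketene) F3, which benzyl (triphenylphosphoranylidene)acetate intercepts in a Wittig reaction to give racemic benzyl 5-[4-(benzyloxy)-3-methoxyphenyl]penta-2,3-dienoate F4. Bis-diene 7 should add across the α,β-double bond of two molecules of the allenoate (toluene, 80–110 °C) with the same orientation, giving the bis(alkylidenecyclohexene) cycloadduct F5. Dilute HCl in THF then removes methanol and the silyl groups and moves the exocyclic double bonds into the rings, giving 17.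

2. **Step 4.**
   - Risk: The second γ-deprotonation may lag, so that the mono-dienolate condenses with the remaining enoate. Silylation may take place partly on carbon. The trimethylsilyl ketene acetals may hydrolyse during isolation.
   - Fallback (sets out from 5, comes back at 17): Soft enolisation avoids any lithium dienolate and installs a hydrolytically robust silyl group. TBSOTf/Et3N (Et2O, 0 °C → rt) should give (3Z,6Z)-1,9-bis(tert-butyldimethylsilyloxy)-1,3,7,9-tetramethoxynona-1,3,6,8-tetraene F6, which tolerates a bicarbonate wash and filtration through deactivated alumina. Cycloaddition with 14 in the presence of BSA, as in step 9, leads through the bis(cyclohexa-1,4-diene) TBS cycloadduct F7 to dibenzyl 3,3'-methylenebis{2-[2-(4-benzyloxy-3-methoxyphenyl)ethyl]-6-(tert-butyldimethylsilyloxy)-4-methoxybenzoate} F8. TBAF/AcOH in THF converts this into 17.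

3. **Step 3.**
   - Risk: Under acid the 1,5-dicarbonyl unit may close to cyclic enol ethers or aldol products before both ketones are enol-etherified. Ketal/enol ether mixtures of mixed geometry may also result.

**Further compounds**
F1 | step 9 | 3-[4-(benzyloxy)-3-methoxyphenyl]propanoic acid | COc1cc(CCC(=O)O)ccc1OCc1ccccc1
F2 | step 9 | 3-[4-(benzyloxy)-3-methoxyphenyl]propanoyl chloride | COc1cc(CCC(=O)Cl)ccc1OCc1ccccc1
F3 | step 9 | 3-[4-(benzyloxy)-3-methoxyphenyl]prop-1-en-1-one (ketene) | COc1cc(CC=C=O)ccc1OCc1ccccc1
F4 | step 9 | benzyl 5-[4-(benzyloxy)-3-methoxyphenyl]penta-2,3-dienoate (racemic) | O=C(OCc1ccccc1)C=C=CCc1ccc(OCc2ccccc2)c(OC)c1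
F5 | step 9 | bis(alkylidenecyclohexene) cycloadduct (undefined mixture of stereoisomers) | COC1=CC(OC)(O[Si](C)(C)C)C(C(=O)OCc2ccccc2)C(=CCc2ccc(OCc3ccccc3)c(OC)c2)C1CC1C(OC)=CC(OC)(O[Si](C)(C)C)C(C(=O)OCc2ccccc2)C1=CCc1ccc(OCc2ccccc2)c(OC)c1
F6 | step 4 | (3Z,6Z)-1,9-bis(tert-butyldimethylsilyloxy)-1,3,7,9-tetramethoxynona-1,3,6,8-tetraene | COC(O[Si](C)(C)C(C)(C)C)=C/C(OC)=C/C/C=C(OC)/C=C(OC)O[Si](C)(C)C(C)(C)C
F7 | step 4 | bis(cyclohexa-1,4-diene) TBS cycloadduct (undefined mixture of stereoisomers) | COC1=CC(OC)(O[Si](C)(C)C(C)(C)C)C(C(=O)OCc2ccccc2)=C(CCc2ccc(OCc3ccccc3)c(OC)c2)C1CC1C(OC)=CC(OC)(O[Si](C)(C)C(C)(C)C)C(C(=O)OCc2ccccc2)=C1CCc1ccc(OCc2ccccc2)c(OC)c1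
F8 | step 4 | dibenzyl 3,3'-methylenebis{2-[2-(4-benzyloxy-3-methoxyphenyl)ethyl]-6-(tert-butyldimethylsilyloxy)-4-methoxybenzoate} | COc1cc(O[Si](C)(C)C(C)(C)C)c(C(=O)OCc2ccccc2)c(CCc2ccc(OCc3ccccc3)c(OC)c2)c1Cc1c(OC)cc(O[Si](C)(C)C(C)(C)C)c(C(=O)OCc2ccccc2)c1CCc1ccc(OCc2ccccc2)c(OC)c1
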